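All runs were computed for an exercise, noise included.

G, the limiting reagent at 1.30 equiv of X, was what I kept the books on: every mole charged had to stand somewhere at 80 min.

| setting | eta | epsilon | flask |
|---|---|---|---|
| G | 0.050 M | 0.20 M | 0.10 M |
| X | 1.3 equiv | 1.3 equiv | 1.30 equiv |
| remark | run made earlier | run made earlier |  |
| time |  |  | 80 min |

| run | time / min | Q / % | D / % |
|---|---|---|---|
| eta | 6.00 | 3 | 0 |
| eta | 12.0 | 7 | 1 |
| eta | 25.0 | 4 | 4 |
| eta | 40.0 | 8 | 7 |
| eta | 80.0 | 11 | 21 |
| epsilon | 6.00 | 5 | 1 |
| epsilon | 12.0 | 18 | 4 |
| epsilon | 25.0 | 22 | 11 |
| epsilon | 40.0 | 20 | 16 |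
| epsilon | 80.0 | 19 | 37 |

(standard deviation of a reading: 2 percentage points)

- at 80 min, what has stopped the reaction, if anything has (X has run out first / forward and back rates have come level / all of G has reacted / it is still moving)
- the Q standing at 80 min, as a percentage of the G charged
- the D standing at 80 min, as a percentage of the G charged
- the E standing at 80 min, as a percentage of the G charged

- the reaction counts as stopped when no species that holds the G changes by six tenths of a point or more over the second half of the time

In the epsilon run Q levelled off while D climbed, so I took D to come from Q and entered both as one item, product. Everything else of the G, reacted or not, went down as the rest. Unreacted G sits in the rest, so the ratio of the two entries still moves with time and is no ratio of two rates; I therefore compared the runs only at equal time.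

In the eta run at 80 min, product stood at 32.0%, a capture ratio, product over rest, of 0.471. In the epsilon run, product stood at 56.0%, a ratio of 1.27. Between these runs the ratio rose with [G] to the power 0.718; I call this power, read at fixed equivalents and time, the capture order. It is a reading and carries the scatter of its entries.

For the flask at 0.10 M, the capture order gave a ratio of 0.774. My books therefore closed with product at 43.6% and a rest of 56.4%, which I did not split.

The forecast said it is still moving, with Q at 13%, D at 28% and E at 5%. Its Q and D add to 41.0%, a little under my product, and it called its E figure “poorly known”.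

The flask gave it is still moving, with Q at 15.1%, D at 28.9% and E at 20.9%.

    G ⇌ L (K = 1.60, k = 0.339 min⁻¹)
    G → E (k = 0.0143 min⁻¹)
    G + X ⇌ J (K = 3.65 L mol⁻¹, k = 0.111 L mol⁻¹ min⁻¹)
    X + L → Q (k = 0.183 L mol⁻¹ min⁻¹)
    X + E ⇌ Z (K = 6.69 L mol⁻¹, k = 0.0395 L mol⁻¹ min⁻¹)
    Q ⇌ D (K = 3.37, k = 0.0398 min⁻¹)

The forecast and the flask parted on E, by 16 percentage points. The flask's capture ratio was 0.783, against my 0.774. A neighbouring flask at 0.25 M of G, with equivalents and time held, takes the same reckoning: the capture order gives a ratio of 1.49, or product at 59.8%. That flask held Q at 19.6% and D at 42.2%, a ratio of 1.62, and its E stood at 13.1%.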